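**Plan**

1. Cuts, last to first: the lactol O–H is traced back to an O–CH(CH3)Ph acetal; the ring A CH2OH to CHO; the seven-membered lactone is cut at C(=O)–O(ring B); the diaryl ether at O–C(ring A); the five-membered lactone at the bond from its carbonyl carbon to the ring B carbon that lies between the phenol carbon and the lactol-bearing carbon.
2. Enabling feature: in ring B the lactone carbonyl carbon is tied through the ring oxygen to the lactol carbon on the neighbouring aromatic carbon. A phenyl carbonate on that oxygen therefore holds a C=O five atoms from the aromatic carbon next to the phenol oxygen, and an aryl magnesium there closes the lactone, completes the hexasubstituted ring B and gives the lactol carbon at its final oxidation level as a stable acetal.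
3. Forward order: ring B aldehyde (steps 1–5), acetal carbonate (6), five-membered lactone (7); ring A fluoroarene (8–10); diaryl ether by SNAr (11); seven-membered lactone (12–13); aldehyde reduction (14); release of the lactol (15).
4. Stereochemistry: the lactol carbon is carried as its acetal with (S)-1-phenylethanol. Step 6 forms both epimers at the acetal carbon, the chromatography of step 7 passes on only the (3R) epimer, and the last step cleaves only the O–CH(CH3)Ph bond, so the four bonds of the stereocentre are never broken.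

Key step: step 7

Assumption: the free lactol can epimerize by ring–chain tautomerism, so it is kept as an acetal until the last step and is taken to hold its configuration when handled cold and free of acid and base.

**Step 1**
Reactants: 1 2,4-dihydroxy-3-methylbenzaldehyde
Product: 2 3-methyl-2,4-bis(prop-2-en-1-yloxy)benzaldehyde
Conditions: allyl bromide (2.5 equiv), K2CO3, DMF, 60 °C
Reagents that add atoms: allyl bromide C=CCBr
Why: Williamson ether synthesis should alkylate both phenols, the hydrogen-bonded 2-OH reacting on warming.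

**Step 2**
Reactants: 2 3-methyl-2,4-bis(prop-2-en-1-yloxy)benzaldehyde
Product: 4 3-methyl-2,4-bis(prop-2-en-1-yloxy)phenol, via aryl formate 3 (not isolated)
Conditions: 30% H2O2, H2SO4 (cat.), MeOH, rt
Reagents that add atoms: hydrogen peroxide OO
Why: Acid-catalysed Dakin oxidation (Baeyer–Villiger-type aryl migration) is favoured for this electron-rich benzaldehyde, H2O2 does not epoxidize the allyl groups, and the formate is methanolysed in the flask.

**Step 3**
Reactants: 4 3-methyl-2,4-bis(prop-2-en-1-yloxy)phenol
Product: 5 2-hydroxy-4-methyl-3,5-bis(prop-2-en-1-yloxy)benzaldehyde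
Conditions: MgCl2, Et3N, (CH2O)n, MeCN, reflux; then 1 M HCl
Reagents that add atoms: paraformaldehyde (as formaldehyde) C=O
Why: Magnesium-mediated ortho-formylation of phenols delivers the formyl group only to the single free position ortho to the phenoxide oxygen.

**Step 4**
Reactants: 5 2-hydroxy-4-methyl-3,5-bis(prop-2-en-1-yloxy)benzaldehyde
Product: 6 2-hydroxy-6-iodo-4-methyl-3,5-bis(prop-2-en-1-yloxy)benzaldehyde
Conditions: NIS, CF3CO2H (cat.), MeCN, 0 °C → rt
Reagents that add atoms: N-iodosuccinimide O=C1CCC(=O)N1I
Why: Electrophilic aromatic iodination can only occur at the one unsubstituted ring carbon, which is ortho and para to the two allyloxy groups.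

**Step 5**
Reactants: 6 2-hydroxy-6-iodo-4-methyl-3,5-bis(prop-2-en-1-yloxy)benzaldehyde
Product: 7 2-[(tert-butyldimethylsilyl)oxy]-6-iodo-4-methyl-3,5-bis(prop-2-en-1-yloxy)benzaldehyde
Conditions: TBSCl, imidazole, DMF, rt
Reagents that add atoms: tert-butyldimethylsilyl chloride CC(C)(C)[Si](C)(C)Cl
Why: Silylation masks the phenol during steps 6 and 7 and lets fluoride release it as the nucleophile of step 11.

**Step 6**
Reactants: 7 2-[(tert-butyldimethylsilyl)oxy]-6-iodo-4-methyl-3,5-bis(prop-2-en-1-yloxy)benzaldehyde; 8 (S)-1-phenylethanol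
Product: 10 {2-[(tert-butyldimethylsilyl)oxy]-6-iodo-4-methyl-3,5-bis(prop-2-en-1-yloxy)phenyl}[(1S)-1-phenylethoxy]methyl phenyl carbonate (both epimers at the acetal carbon), via chloromethyl phenyl carbonate 9 (not isolated)
Conditions: PhOCOCl (1.05 equiv), pyridine (5 mol %), CH2Cl2, 0 °C → rt; then 8, AgOSO2CF3, 2,6-lutidine, −40 → 0 °C
Reagents that add atoms: phenyl chloroformate O=C(Cl)Oc1ccccc1
Why: Chloride-catalysed addition of a chloroformate across the aldehyde C=O gives the α-chloroalkyl carbonate, and a silver-promoted Koenigs–Knorr-type substitution of the benzylic chloride by the alcohol gives the acetal carbonate without stereocontrol at the acetal carbon.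

**Step 7**
Reactants: 10 {2-[(tert-butyldimethylsilyl)oxy]-6-iodo-4-methyl-3,5-bis(prop-2-en-1-yloxy)phenyl}[(1S)-1-phenylethoxy]methyl phenyl carbonate
Product: 12 (3R)-4-[(tert-butyldimethylsilyl)oxy]-6-methyl-3-[(1S)-1-phenylethoxy]-5,7-bis(prop-2-en-1-yloxy)-2-benzofuran-1(3H)-one, via arylmagnesium chloride 11 (not isolated)
Conditions: i-PrMgCl·LiCl (1.1 equiv), THF, −30 → 0 °C; aq. NH4Cl; chromatography on silica to remove the (3S) epimer
Reagents that add atoms: none
Why: Iodine–magnesium exchange gives the arylmagnesium 11 at the ring carbon between the allyloxy carbon and the acetal-bearing carbon, and this carbon adds to the carbonate carbonyl five atoms away to give a cyclic magnesium alkoxide that expels phenoxide, a better leaving group by about three pKa units than the ring hemiacetal oxygen, leaving the lactone. The closest known reaction type is the Parham cyclization of ortho-metalated benzyl carbonates and carbamates to phthalides. The five-membered ring closes in the 5-exo-trig mode onto the carbonate C=O. No stereocentre is made in the C–C bond formation: the acetal carbon enters as both epimers with its bonds untouched, and because the (S)-1-phenylethyl group makes the two cyclized acetals diastereomers, chromatography should deliver the (3R) epimer 12 and remove the (3S) epimer, so that at most half of the material is carried on. The step needs exchange to outrun addition of i-PrMgCl to the carbonate and ring closure to outrun intermolecular acyl transfer, which the fast exchange of an aryl iodide flanked by two chelating oxygens at low temperature and the five-membered transition state should secure. It completes the hexasubstituted ring B and delivers the lactol carbon at its final oxidation level in a form that stores its configuration.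

**Step 8**
Reactants: 13 1-fluoro-3-methoxy-5-methylbenzene
Product: 15 2-fluoro-6-methoxy-4-methylbenzaldehyde, via aryllithium 14 (not isolated)
Conditions: n-BuLi, THF, −78 °C; DMF; aq. NH4Cl
Reagents that add atoms: N,N-dimethylformamide CN(C)C=O
Why: Directed ortho-lithiation removes the most acidic proton, the one flanked by fluorine and methoxy, and the aryllithium is formylated by DMF.

**Step 9**
Reactants: 15 2-fluoro-6-methoxy-4-methylbenzaldehyde
Product: 16 3-bromo-2-fluoro-6-methoxy-4-methylbenzaldehyde
Conditions: NBS, MeCN, rt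
Reagents that add atoms: N-bromosuccinimide O=C1CCC(=O)N1Br
Why: Electrophilic aromatic bromination should go para to the methoxy group, a position that is also ortho to fluorine and meta to the formyl group.

**Step 10**
Reactants: 16 3-bromo-2-fluoro-6-methoxy-4-methylbenzaldehyde
Product: 19 prop-2-en-1-yl 2-fluoro-3-formyl-4-methoxy-6-methylbenzoate, via lithium amino alkoxide 17 (not isolated), via aryllithium 18 (not isolated)
Conditions: LiN(CH3)CH2CH2N(CH3)2 [from CH3NHCH2CH2N(CH3)2 and n-BuLi], THF, −78 → −20 °C; n-BuLi, −78 °C; ClCO2CH2CH=CH2, −78 °C → rt; aq. citric acid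
Reagents that add atoms: allyl chloroformate C=CCOC(Cl)=O
Why: The aldehyde is protected in the flask as its lithium α-amino alkoxide, bromine–lithium exchange at −78 °C stays below the temperature of LiF loss to an aryne, and acylation with the chloroformate followed by acidic work-up returns the aldehyde.

**Step 11**
Reactants: 12 (3R)-4-[(tert-butyldimethylsilyl)oxy]-6-methyl-3-[(1S)-1-phenylethoxy]-5,7-bis(prop-2-en-1-yloxy)-2-benzofuran-1(3H)-one; 19 prop-2-en-1-yl 2-fluoro-3-formyl-4-methoxy-6-methylbenzoate
Product: 21 prop-2-en-1-yl 3-formyl-4-methoxy-6-methyl-2-({(3R)-6-methyl-1-oxo-3-[(1S)-1-phenylethoxy]-5,7-bis(prop-2-en-1-yloxy)-1,3-dihydro-2-benzofuran-4-yl}oxy)benzoate, via cesium phenoxide 20 (not isolated)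
Conditions: CsF, DMF, rt → 50 °C
Reagents that add atoms: none
Why: Fluoride removes the silyl group and the phenoxide displaces the fluoride activated by an ortho ester and an ortho formyl group (nucleophilic aromatic substitution), under aprotic basic conditions that leave the acetal carbon alone.

**Step 12**
Reactants: 21 prop-2-en-1-yl 3-formyl-4-methoxy-6-methyl-2-({(3R)-6-methyl-1-oxo-3-[(1S)-1-phenylethoxy]-5,7-bis(prop-2-en-1-yloxy)-1,3-dihydro-2-benzofuran-4-yl}oxy)benzoate
Product: 22 2-({(3R)-5,7-dihydroxy-6-methyl-1-oxo-3-[(1S)-1-phenylethoxy]-1,3-dihydro-2-benzofuran-4-yl}oxy)-3-formyl-4-methoxy-6-methylbenzoic acid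
Conditions: Pd(PPh3)4 (5 mol %), 4-MeC6H4SO2Na, THF–MeOH, rt; then dil. HCl
Reagents that add atoms: none
Why: Tsuji–Trost-type deallylation by zerovalent palladium ionizes the two aryl allyl ethers and the allyl ester, and the sulfinate traps the allyl groups under near-neutral conditions that spare the aldehyde and the acetal.

**Step 13**
Reactants: 22 2-({(3R)-5,7-dihydroxy-6-methyl-1-oxo-3-[(1S)-1-phenylethoxy]-1,3-dihydro-2-benzofuran-4-yl}oxy)-3-formyl-4-methoxy-6-methylbenzoic acid
Product: 23 (1R)-4-hydroxy-10-methoxy-5,8-dimethyl-3,7-dioxo-1-[(1S)-1-phenylethoxy]-1,3-dihydro-7H-isobenzofuro[4,5-b][1,4]benzodioxepine-11-carbaldehyde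
Conditions: DCC, DMAP (cat.), CH2Cl2 (0.005 M), 0 °C → rt
Reagents that add atoms: none
Why: Steglich-type lactonization closes the seven-membered ring because only the hydroxyl next to the diaryl ether oxygen can reach the activated acid, the other phenol being hydrogen-bonded to the five-membered lactone carbonyl and out of reach.

**Step 14**
Reactants: 23 (1R)-4-hydroxy-10-methoxy-5,8-dimethyl-3,7-dioxo-1-[(1S)-1-phenylethoxy]-1,3-dihydro-7H-isobenzofuro[4,5-b][1,4]benzodioxepine-11-carbaldehyde
Product: 24 (1R)-4-hydroxy-11-(hydroxymethyl)-10-methoxy-5,8-dimethyl-1-[(1S)-1-phenylethoxy]-1H-isobenzofuro[4,5-b][1,4]benzodioxepine-3,7-dione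
Conditions: NaBH4, THF–MeOH, −20 °C; aq. NH4Cl
Reagents that add atoms: none
Why: Borohydride reduction of the aryl aldehyde is far faster at low temperature than attack on either lactone, and the new benzylic alkoxide sits meta to the seven-membered lactone carbonyl and cannot add to it.

**Step 15**
Reactants: 24 (1R)-4-hydroxy-11-(hydroxymethyl)-10-methoxy-5,8-dimethyl-1-[(1S)-1-phenylethoxy]-1H-isobenzofuro[4,5-b][1,4]benzodioxepine-3,7-dione
Product: 25 (1R)-1,4-dihydroxy-11-(hydroxymethyl)-10-methoxy-5,8-dimethyl-1H-isobenzofuro[4,5-b][1,4]benzodioxepine-3,7-dione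
Conditions: H2 (1 atm), 10% Pd/C, EtOAc, rt; filtration and evaporation below 20 °C
Reagents that add atoms: none
Why: Hydrogenolysis should cleave the secondary benzylic C–O bond of the unhindered 1-phenylethyl group, while the benzylic C–O bonds on the penta- and hexasubstituted rings cannot lie flat on the catalyst, so the acetal carbon keeps its four bonds and its (R) configuration.

**Compound list**

1 | 2,4-dihydroxy-3-methylbenzaldehyde | O=Cc1ccc(O)c(C)c1O | starting material
2 | 3-methyl-2,4-bis(prop-2-en-1-yloxy)benzaldehyde | O=Cc1ccc(OCC=C)c(C)c1OCC=C | intermediate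
3 | 3-methyl-2,4-bis(prop-2-en-1-yloxy)phenyl formate | O=COc1ccc(OCC=C)c(C)c1OCC=C | intermediate
4 | 3-methyl-2,4-bis(prop-2-en-1-yloxy)phenol | Oc1ccc(OCC=C)c(C)c1OCC=C | intermediate
5 | 2-hydroxy-4-methyl-3,5-bis(prop-2-en-1-yloxy)benzaldehyde | O=Cc1cc(OCC=C)c(C)c(OCC=C)c1O | intermediate
6 | 2-hydroxy-6-iodo-4-methyl-3,5-bis(prop-2-en-1-yloxy)benzaldehyde | O=Cc1c(I)c(OCC=C)c(C)c(OCC=C)c1O | intermediate
7 | 2-[(tert-butyldimethylsilyl)oxy]-6-iodo-4-methyl-3,5-bis(prop-2-en-1-yloxy)benzaldehyde | O=Cc1c(I)c(OCC=C)c(C)c(OCC=C)c1O[Si](C)(C)C(C)(C)C | intermediate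
8 | (S)-1-phenylethanol | C[C@H](O)c1ccccc1 | starting material
9 | chloro{2-[(tert-butyldimethylsilyl)oxy]-6-iodo-4-methyl-3,5-bis(prop-2-en-1-yloxy)phenyl}methyl phenyl carbonate (racemic) | O=C(Oc1ccccc1)OC(Cl)c1c(I)c(OCC=C)c(C)c(OCC=C)c1O[Si](C)(C)C(C)(C)C | intermediate
10 | {2-[(tert-butyldimethylsilyl)oxy]-6-iodo-4-methyl-3,5-bis(prop-2-en-1-yloxy)phenyl}[(1S)-1-phenylethoxy]methyl phenyl carbonate (both epimers at the acetal carbon, left open in the SMILES) | O=C(Oc1ccccc1)OC(O[C@@H](C)c1ccccc1)c1c(I)c(OCC=C)c(C)c(OCC=C)c1O[Si](C)(C)C(C)(C)C | intermediate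
11 | arylmagnesium chloride of 10 (MgCl in place of I; both epimers at the acetal carbon, left open in the SMILES) | O=C(Oc1ccccc1)OC(O[C@@H](C)c1ccccc1)c1c([Mg]Cl)c(OCC=C)c(C)c(OCC=C)c1O[Si](C)(C)C(C)(C)C | intermediate
12 | (3R)-4-[(tert-butyldimethylsilyl)oxy]-6-methyl-3-[(1S)-1-phenylethoxy]-5,7-bis(prop-2-en-1-yloxy)-2-benzofuran-1(3H)-one | CC(C)(C)[Si](C)(C)Oc1c(OCC=C)c(C)c(OCC=C)c2c1[C@H](O[C@@H](C)c1ccccc1)OC2=O | intermediate
13 | 1-fluoro-3-methoxy-5-methylbenzene | COc1cc(C)cc(F)c1 | starting material
14 | (2-fluoro-6-methoxy-4-methylphenyl)lithium | COc1cc(C)cc(F)c1[Li] | intermediate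
15 | 2-fluoro-6-methoxy-4-methylbenzaldehyde | COc1cc(C)cc(F)c1C=O | intermediate
16 | 3-bromo-2-fluoro-6-methoxy-4-methylbenzaldehyde | COc1cc(C)c(Br)c(F)c1C=O | intermediate
17 | lithium (3-bromo-2-fluoro-6-methoxy-4-methylphenyl){[2-(dimethylamino)ethyl](methyl)amino}methanolate (racemic) | COc1cc(C)c(Br)c(F)c1C(O[Li])N(C)CCN(C)C | intermediate
18 | 3-lithio analogue of 17 (Li in place of Br) | COc1cc(C)c([Li])c(F)c1C(O[Li])N(C)CCN(C)C | intermediate
19 | prop-2-en-1-yl 2-fluoro-3-formyl-4-methoxy-6-methylbenzoate | COc1cc(C)c(C(=O)OCC=C)c(F)c1C=O | intermediate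
20 | cesium (3R)-6-methyl-1-oxo-3-[(1S)-1-phenylethoxy]-5,7-bis(prop-2-en-1-yloxy)-1,3-dihydro-2-benzofuran-4-olate | [Cs+].[O-]c1c(OCC=C)c(C)c(OCC=C)c2c1[C@H](O[C@@H](C)c1ccccc1)OC2=O | intermediate
21 | prop-2-en-1-yl 3-formyl-4-methoxy-6-methyl-2-({(3R)-6-methyl-1-oxo-3-[(1S)-1-phenylethoxy]-5,7-bis(prop-2-en-1-yloxy)-1,3-dihydro-2-benzofuran-4-yl}oxy)benzoate | COc1cc(C)c(C(=O)OCC=C)c(Oc2c(OCC=C)c(C)c(OCC=C)c3c2[C@H](O[C@@H](C)c2ccccc2)OC3=O)c1C=O | intermediate
22 | 2-({(3R)-5,7-dihydroxy-6-methyl-1-oxo-3-[(1S)-1-phenylethoxy]-1,3-dihydro-2-benzofuran-4-yl}oxy)-3-formyl-4-methoxy-6-methylbenzoic acid | COc1cc(C)c(C(=O)O)c(Oc2c(O)c(C)c(O)c3c2[C@H](O[C@@H](C)c2ccccc2)OC3=O)c1C=O | intermediate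
23 | (1R)-4-hydroxy-10-methoxy-5,8-dimethyl-3,7-dioxo-1-[(1S)-1-phenylethoxy]-1,3-dihydro-7H-isobenzofuro[4,5-b][1,4]benzodioxepine-11-carbaldehyde | COc1cc(C)c2c(c1C=O)Oc1c(c(C)c(O)c3c1[C@H](O[C@@H](C)c1ccccc1)OC3=O)OC2=O | intermediate
24 | (1R)-4-hydroxy-11-(hydroxymethyl)-10-methoxy-5,8-dimethyl-1-[(1S)-1-phenylethoxy]-1H-isobenzofuro[4,5-b][1,4]benzodioxepine-3,7-dione | COc1cc(C)c2c(c1CO)Oc1c(c(C)c(O)c3c1[C@H](O[C@@H](C)c1ccccc1)OC3=O)OC2=O | intermediate
25 | (1R)-1,4-dihydroxy-11-(hydroxymethyl)-10-methoxy-5,8-dimethyl-1H-isobenzofuro[4,5-b][1,4]benzodioxepine-3,7-dione | COc1cc(C)c2c(c1CO)Oc1c(c(C)c(O)c3c1[C@H](O)OC3=O)OC2=O | target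

**Step count and risks**

Total steps: 15. Longest linear sequence: 12 (steps 1–7 and 11–15; steps 8–10 make the ring A fragment).

Step 7. The iodine–magnesium exchange at the doubly flanked, electron-rich iodide may be too slow, so that the Grignard reagent adds to the phenyl carbonate. The cyclic tetrahedral intermediate may also collapse by loss of the ring oxygen, opening the new ring and losing the 1-phenylethoxy group, or the magnesium salts may ionize the acetal carbonate. Fallback: set out from 7. The aldehyde is protected in the flask as its lithium α-amino alkoxide with LiN(CH3)CH2CH2N(CH3)2, iodine–lithium exchange is run with t-BuLi at −78 °C, and the aryllithium is quenched with CO2 and acidified. This should give the racemic lactol 4-[(tert-butyldimethylsilyl)oxy]-3-hydroxy-6-methyl-5,7-bis(prop-2-en-1-yloxy)-2-benzofuran-1(3H)-one F1, in which the carbon comes from CO2 and the ring closes at oxygen. Acetalization of F1 with 8 under pyridinium p-toluenesulfonate catalysis with removal of water should give the two epimeric acetals, and the route is rejoined at 12 after the same chromatographic separation.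

Step 6. Addition of the chloroformate to the hindered, di-ortho-substituted aldehyde may be incomplete, the alcohol may attack the carbonate carbonyl instead of the chlorine-bearing carbon, or the acetal carbonate may ionize and decompose on handling. Fallback: set out from 7. Palladium-catalysed alkoxycarbonylation of the iodide (Pd(OAc)2, Xantphos, CO, 8, Et3N, toluene, 80 °C) should give the open-chain ester (1S)-1-phenylethyl 2,4-bis(prop-2-en-1-yloxy)-5-[(tert-butyldimethylsilyl)oxy]-6-formyl-3-methylbenzoate F2. A catalytic amount of the lithium alkoxide of 8 in THF should then isomerize F2 to the cyclic acetals, by addition of the alkoxide to the aldehyde and lactonization of the hemiacetal alkoxide onto the ester. The route is rejoined at 12 after separation of the epimers.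

Step 15. Hydrogenolysis may overrun to the benzylic C–O bond of the ring A alcohol or to the acetal C–O bonds, or cleavage of the hindered secondary benzylic ether may be slow enough that the freed lactol epimerizes during long exposure. Fallback: set out from 24 and cleave the ether by acidolysis at the secondary benzylic carbon with BCl3 and pentamethylbenzene as cation scavenger in CH2Cl2 at −78 °C. This ionizes the O–CH(CH3)Ph bond on the side of the 1-phenylethyl cation and leaves the acetal carbon–oxygen bonds intact. The route is rejoined at 25 and no new intermediate is formed.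

**Further compounds**

F1 | step 7 | 4-[(tert-butyldimethylsilyl)oxy]-3-hydroxy-6-methyl-5,7-bis(prop-2-en-1-yloxy)-2-benzofuran-1(3H)-one (racemic) | CC(C)(C)[Si](C)(C)Oc1c(OCC=C)c(C)c(OCC=C)c2c1C(O)OC2=O
F2 | step 6 | (1S)-1-phenylethyl 2,4-bis(prop-2-en-1-yloxy)-5-[(tert-butyldimethylsilyl)oxy]-6-formyl-3-methylbenzoate | C[C@H](OC(=O)c1c(OCC=C)c(C)c(OCC=C)c(O[Si](C)(C)C(C)(C)C)c1C=O)c1ccccc1
F0 | step 15 | none | none
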